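The plan disconnects the only stereocentre, Ca, from two of its three carbon neighbours, chromone C3 and the diarylmethine carbon Cb (the third is C9, the acyl carbon of ring A), together with the O1–C2 bond of ring C. It exploits the fact that ring C, opened at O1–C2, is an o-hydroxyaryl enaminone whose C3 is a carbon nucleophile. In one operation a carbene from an aryl diazoketone (Ca) is joined to enaminone C3 and to a quinone methide made in the flask from bis(4-hydroxyphenyl)methanol (Cb) under Rh2(OAc)4 and a chiral phosphoric acid, and ring C is then closed. Each partner needs at most two steps from a commercial phenol.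

Key step: step 6

Labels: ring A = the 2-hydroxy-4-methoxyphenyl ring; C9 = its ketone carbon; Ca = the adjacent CH stereocentre; Cb = the CH carrying the two 4-hydroxyphenyl rings; O1, C2, C3 = chromone positions; ring C = the pyranone ring.

Structure check: target, precursor skeletons and key-step product agree atom for atom. Ca is (R) (priorities C9 > C3 > Cb > H). No connectivity or configuration needed correction.

Design changes (skeletons and disconnection unchanged):
(a) Both masked phenols are triisopropylsilyl ethers, not acetals. An acetal or alkyl ether ortho to the diazoketone would offer a basic oxygen and activated O–CH2 bonds to the carbene (five-membered oxonium ylide, C–H insertion). The bulky, weakly basic silyl ether should not.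
(b) Silyl ethers come off with buffered fluoride. This avoids the protic acid that acetal cleavage needs, which could enolise Ca or ionise the Ca–Cb bond.
(c) Ring closure is held back until the carbene stage is over and is then driven with acetic acid. The dimethylamine is thus released only after the chiral acid has done its work and cannot neutralise it.
(d) Both phenols of the benzhydrol stay free. One is needed to form the quinone methide, and keeping the two rings identical keeps Cb non-stereogenic.

Assumption: the facial sense exerted by the chiral phosphoric acid cannot be predicted with confidence; the (R)-acid is written, and its mirror image would be used if the (2S)-product should form.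

Step 1
Reactants: 1 2'-hydroxy-4'-methoxyacetophenone (paeonol)
Product: 2 1-[4-methoxy-2-(triisopropylsilyloxy)phenyl]ethanone
Conditions: iPr3SiOTf, 2,6-lutidine, CH2Cl2, 0 °C to rt
Reagents that add atoms: triisopropylsilyl trifluoromethanesulfonate, CC(C)[Si](OS(=O)(=O)C(F)(F)F)(C(C)C)C(C)C
Why: O-silylation of the chelated phenol with a silyl triflate and a hindered pyridine base is standard, and the resulting bulky, weakly basic silyl ether should neither form an oxonium ylide with, nor offer activated C–H bonds to, the carbene generated later at the neighbouring acyl group.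

Step 2
Reactants: 2 1-[4-methoxy-2-(triisopropylsilyloxy)phenyl]ethanone
Product: 4 2-diazo-1-[4-methoxy-2-(triisopropylsilyloxy)phenyl]ethanone, via trifluoroacetyl ketone 3 (not isolated)
Conditions: LiN(SiMe3)2, THF, −78 °C; CF3CO2CH2CF3; aqueous NH4Cl; then MeSO2N3, Et3N, H2O, MeCN, rt
Reagents that add atoms: methanesulfonyl azide, CS(=O)(=O)N=[N+]=[N-] (the two diazo nitrogen atoms); 2,2,2-trifluoroethyl trifluoroacetate, O=C(OCC(F)(F)F)C(F)(F)F (trifluoroacetyl group of 3 only, lost again)
Why: Deacylative Regitz-type diazo transfer: Claisen trifluoroacetylation of the kinetic lithium enolate activates the methyl group, and the sulfonyl azide then delivers N2 while the trifluoroacetyl group leaves on the sulfonamide nitrogen, conditions that an aryl triisopropylsilyl ether and an anisole should tolerate.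

Step 3
Reactants: 5 2',4'-dihydroxyacetophenone
Product: 6 1-[2-hydroxy-4-(triisopropylsilyloxy)phenyl]ethanone
Conditions: iPr3SiCl (1.05 equiv), imidazole, DMF, 0 °C to rt
Reagents that add atoms: chlorotriisopropylsilane, CC(C)[Si](Cl)(C(C)C)C(C)C
Why: Regioselective O-silylation, since the 2-hydroxyl is locked in a hydrogen bond to the ketone and one equivalent of the bulky chlorosilane should react only at the free, more acidic 4-hydroxyl.

Step 4
Reactants: 6 1-[2-hydroxy-4-(triisopropylsilyloxy)phenyl]ethanone
Product: 7 (E)-3-(dimethylamino)-1-[2-hydroxy-4-(triisopropylsilyloxy)phenyl]prop-2-en-1-one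
Conditions: Me2NCH(OMe)2, toluene, 80 °C
Reagents that add atoms: N,N-dimethylformamide dimethyl acetal, COC(OC)N(C)C
Why: Condensation of the methyl ketone with the amide acetal (enaminone formation) is the standard reaction of 2'-hydroxyacetophenones, gives the (E)-vinylogous amide with the chelated phenol left free, and the hindered silyl ether should resist the methanol released.

Step 5
Reactants: 8 4,4'-dihydroxybenzophenone
Product: 9 bis(4-hydroxyphenyl)methanol
Conditions: NaBH4, THF/MeOH, 0 °C to rt; aqueous NH4Cl quench
Reagents that add atoms: none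
Why: Borohydride reduction of the diaryl ketone at or below room temperature with a near-neutral quench should stop at the benzhydrol, because neither heat nor acid is present to ionise it to the quinone methide.

Step 6
Reactants: 4 2-diazo-1-[4-methoxy-2-(triisopropylsilyloxy)phenyl]ethanone, 7 (E)-3-(dimethylamino)-1-[2-hydroxy-4-(triisopropylsilyloxy)phenyl]prop-2-en-1-one, 9 bis(4-hydroxyphenyl)methanol
Product: 12 (2R)-1-[4-methoxy-2-(triisopropylsilyloxy)phenyl]-2-[4-oxo-7-(triisopropylsilyloxy)-4H-chromen-3-yl]-3,3-bis(4-hydroxyphenyl)propan-1-one, via quinone methide 10 (not isolated), via open-chain enaminone adduct 11 (not isolated)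
Conditions: Rh2(OAc)4 (2 mol%), (R)-3,3'-bis(2,4,6-triisopropylphenyl)-1,1'-binaphthalene-2,2'-diyl hydrogen phosphate (10 mol%), 4 Å molecular sieves, CH2Cl2, 0 °C, 7 (1.5 equiv), 9 (1.0 equiv), 4 (1.4 equiv) added over 4 h; then AcOH, 35 °C
Reagents that add atoms: none
Why: Proposed new method: Rh2(OAc)4 turns 4 into an electrophilic carbene that the enaminone carbon of 7 (future C3) attacks, giving an iminium–enol zwitterion; its enol carbon Ca then adds, inside the hydrogen-bonded chiral phosphate assembly, to Cb of quinone methide 10, which the same acid forms from 9 by loss of water, and loss of the C3 proton leaves the neutral enaminone 11, so that no amine is set free while the chiral acid is at work. The closest known reaction types are the trapping of carbene-derived enols and zwitterions by electrophiles under Rh2(OAc)4 and chiral phosphoric acid co-catalysis and the carbene-initiated conversion of o-hydroxyaryl enaminones into 3-substituted chromones; their merger with a quinone methide made in the flask is new. Ring C is closed afterwards by 6-endo-trig addition of the phenol oxygen O1 to C2 and elimination of dimethylamine, which the acetic acid added after the carbene stage promotes and holds as its salt, so that the base can neither neutralise the chiral acid nor epimerise Ca. Ca is set in the Ca–Cb bond formation: the phosphate binds the enol hydroxyl and the quinone methide oxygen at once and leaves one enol face open, while Cb with its two identical aryl groups is not stereogenic. The step needs attack on the carbene by C3 in preference to the O–H groups, and capture of the enol by 10 before a proton shifts to Ca. The enaminone carbon is the strongest nucleophile present and its own phenol is tied into a hydrogen bond with the ketone, 10 is unhindered at Cb, 4 has no β-hydrogen and only a bulky, weakly basic silyl ether near the carbene, and slow addition of 4 keeps the zwitterion far more dilute than its quinone methide partner.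

Step 7
Reactants: 12 (2R)-1-[4-methoxy-2-(triisopropylsilyloxy)phenyl]-2-[4-oxo-7-(triisopropylsilyloxy)-4H-chromen-3-yl]-3,3-bis(4-hydroxyphenyl)propan-1-one
Product: 13 (2R)-1-(2-hydroxy-4-methoxyphenyl)-2-(7-hydroxy-4-oxo-4H-chromen-3-yl)-3,3-bis(4-hydroxyphenyl)propan-1-one
Conditions: Bu4NF, AcOH (1:1.5), THF, 0 °C
Reagents that add atoms: none
Why: Fluoride-induced cleavage of the two aryl silyl ethers, buffered with acetic acid so that neither Ca–H is deprotonated nor a phenoxide can trigger retro-1,6-addition, touches no bond at Ca and should therefore return the target with the (R) configuration intact.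

Compound list
1 | 2'-hydroxy-4'-methoxyacetophenone (paeonol) | CC(=O)c1ccc(OC)cc1O | starting material
2 | 1-[4-methoxy-2-(triisopropylsilyloxy)phenyl]ethanone | CC(=O)c1ccc(OC)cc1O[Si](C(C)C)(C(C)C)C(C)C | intermediate
3 | 4,4,4-trifluoro-1-[4-methoxy-2-(triisopropylsilyloxy)phenyl]butane-1,3-dione (trifluoroacetyl ketone, formed and used in the flask in step 2) | O=C(CC(=O)C(F)(F)F)c1ccc(OC)cc1O[Si](C(C)C)(C(C)C)C(C)C | intermediate
4 | 2-diazo-1-[4-methoxy-2-(triisopropylsilyloxy)phenyl]ethanone | COc1ccc(C(=O)C=[N+]=[N-])c(O[Si](C(C)C)(C(C)C)C(C)C)c1 | intermediate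
5 | 2',4'-dihydroxyacetophenone | CC(=O)c1ccc(O)cc1O | starting material
6 | 1-[2-hydroxy-4-(triisopropylsilyloxy)phenyl]ethanone | CC(=O)c1ccc(O[Si](C(C)C)(C(C)C)C(C)C)cc1O | intermediate
7 | (E)-3-(dimethylamino)-1-[2-hydroxy-4-(triisopropylsilyloxy)phenyl]prop-2-en-1-one | CN(C)/C=C/C(=O)c1ccc(O[Si](C(C)C)(C(C)C)C(C)C)cc1O | intermediate
8 | 4,4'-dihydroxybenzophenone | O=C(c1ccc(O)cc1)c1ccc(O)cc1 | starting material
9 | bis(4-hydroxyphenyl)methanol | OC(c1ccc(O)cc1)c1ccc(O)cc1 | intermediate
10 | 4-[(4-hydroxyphenyl)methylidene]cyclohexa-2,5-dien-1-one (quinone methide, formed and used in the flask in step 6) | O=C1C=CC(=Cc2ccc(O)cc2)C=C1 | intermediate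
11 | (3R)-3-[bis(4-hydroxyphenyl)methyl]-2-[(dimethylamino)methylidene]-1-[2-hydroxy-4-(triisopropylsilyloxy)phenyl]-4-[4-methoxy-2-(triisopropylsilyloxy)phenyl]butane-1,4-dione (open-chain adduct, enamine geometry not fixed, formed and used in the flask in step 6) | COc1ccc(C(=O)[C@@H](C(=CN(C)C)C(=O)c2ccc(O[Si](C(C)C)(C(C)C)C(C)C)cc2O)C(c2ccc(O)cc2)c2ccc(O)cc2)c(O[Si](C(C)C)(C(C)C)C(C)C)c1 | intermediate
12 | (2R)-1-[4-methoxy-2-(triisopropylsilyloxy)phenyl]-2-[4-oxo-7-(triisopropylsilyloxy)-4H-chromen-3-yl]-3,3-bis(4-hydroxyphenyl)propan-1-one | COc1ccc(C(=O)[C@@H](c2coc3cc(O[Si](C(C)C)(C(C)C)C(C)C)ccc3c2=O)C(c2ccc(O)cc2)c2ccc(O)cc2)c(O[Si](C(C)C)(C(C)C)C(C)C)c1 | intermediate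
13 | (2R)-1-(2-hydroxy-4-methoxyphenyl)-2-(7-hydroxy-4-oxo-4H-chromen-3-yl)-3,3-bis(4-hydroxyphenyl)propan-1-one (CNP0178475.1) | COc1ccc(C(=O)[C@@H](c2coc3cc(O)ccc3c2=O)C(c2ccc(O)cc2)c2ccc(O)cc2)c(O)c1 | target

Total step count: 7 steps.
Longest linear sequence: 4 steps (1 → 2 → 4 → 12 → 13).

Steps most likely to fail

Step 6. The carbene may be consumed by insertion into the phenolic O–H bonds of 9. The zwitterion may collapse by proton transfer to the two-component chromone before it meets the quinone methide. The quinone methide may oligomerise by arylation of phenol rings, dimethylamine may be released early and neutralise the chiral acid, or facial selectivity in the ion pair may be poor. The fallback uses known chemistry, sets out from 4 and 7 and rejoins the route at 12. Rh2(OAc)4 alone in CH2Cl2 should couple 4 and 7 by the established carbene insertion and chromone annulation to the achiral ketone 1-[4-methoxy-2-(triisopropylsilyloxy)phenyl]-2-[4-oxo-7-(triisopropylsilyloxy)-4H-chromen-3-yl]ethanone F1. Acid-catalysed dehydrative alkylation of its enol with 9 (diphenyl phosphate, 1,2-dichloroethane, 40 °C; 1,6-addition of an enolisable ketone to the quinone methide) should then give the racemic 1-[4-methoxy-2-(triisopropylsilyloxy)phenyl]-2-[4-oxo-7-(triisopropylsilyloxy)-4H-chromen-3-yl]-3,3-bis(4-hydroxyphenyl)propan-1-one F2. Preparative chromatography on a chiral stationary phase (amylose tris(3,5-dimethylphenylcarbamate), hexane/2-propanol) would separate 12 from the (2S)-enantiomer of 12 F3.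

Step 2. The lithium enolate may attack the neighbouring silyl ether (silyl migration), or the silyl group may be lost in the aqueous amine stage, after which the free o-hydroxy diazoketone would close to a benzofuranone. The fallback sets out from 2 and rejoins at 4. α-Bromination with phenyltrimethylammonium tribromide (THF, 0 °C) should give 2-bromo-1-[4-methoxy-2-(triisopropylsilyloxy)phenyl]ethanone F4. Treatment with N,N'-ditosylhydrazine and DBU (THF, 0 °C) should then form the diazoketone by N-alkylation and twofold sulfinate elimination, with no enolate acylation involved.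

Step 5. Reduction may stall because the phenoxide deactivates the ketone, may run on to the diarylmethane through the quinone methide, or the benzhydrol may self-condense during work-up. The fallback sets out from 8 and rejoins at 9. Silylation (tBuMe2SiCl, imidazole, DMF) should give bis[4-(tert-butyldimethylsilyloxy)phenyl]methanone F5. NaBH4 reduction (THF/MeOH) should give bis[4-(tert-butyldimethylsilyloxy)phenyl]methanol F6, in which no phenoxide can form. Desilylation with Bu4NF buffered by AcOH at 0 °C then gives 9, to be used at once.

Further compounds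
F1 | step 6 | 1-[4-methoxy-2-(triisopropylsilyloxy)phenyl]-2-[4-oxo-7-(triisopropylsilyloxy)-4H-chromen-3-yl]ethanone | COc1ccc(C(=O)Cc2coc3cc(O[Si](C(C)C)(C(C)C)C(C)C)ccc3c2=O)c(O[Si](C(C)C)(C(C)C)C(C)C)c1
F2 | step 6 | racemic 1-[4-methoxy-2-(triisopropylsilyloxy)phenyl]-2-[4-oxo-7-(triisopropylsilyloxy)-4H-chromen-3-yl]-3,3-bis(4-hydroxyphenyl)propan-1-one | COc1ccc(C(=O)C(c2coc3cc(O[Si](C(C)C)(C(C)C)C(C)C)ccc3c2=O)C(c2ccc(O)cc2)c2ccc(O)cc2)c(O[Si](C(C)C)(C(C)C)C(C)C)c1
F3 | step 6 | (2S)-1-[4-methoxy-2-(triisopropylsilyloxy)phenyl]-2-[4-oxo-7-(triisopropylsilyloxy)-4H-chromen-3-yl]-3,3-bis(4-hydroxyphenyl)propan-1-one (enantiomer of 12) | COc1ccc(C(=O)[C@H](c2coc3cc(O[Si](C(C)C)(C(C)C)C(C)C)ccc3c2=O)C(c2ccc(O)cc2)c2ccc(O)cc2)c(O[Si](C(C)C)(C(C)C)C(C)C)c1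
F4 | step 2 | 2-bromo-1-[4-methoxy-2-(triisopropylsilyloxy)phenyl]ethanone | COc1ccc(C(=O)CBr)c(O[Si](C(C)C)(C(C)C)C(C)C)c1
F5 | step 5 | bis[4-(tert-butyldimethylsilyloxy)phenyl]methanone | O=C(c1ccc(O[Si](C)(C)C(C)(C)C)cc1)c1ccc(O[Si](C)(C)C(C)(C)C)cc1
F6 | step 5 | bis[4-(tert-butyldimethylsilyloxy)phenyl]methanol | OC(c1ccc(O[Si](C)(C)C(C)(C)C)cc1)c1ccc(O[Si](C)(C)C(C)(C)C)cc1
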